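With drimane numbering (C4 CMe2, C5 carbinol, C8 CHMe, C9 quaternary, C10 ring-fusion CH, C11 benzylic CH2), everything rests on disconnecting C11–C9 into an aryl aldehyde carbon and a C8 silyl enol ether. The key step exploits the 1,3-diaxial relationship on ring B between the C5 oxygen and the C9–C11 bond: 2,3,5,6-tetramethoxybenzaldehyde condenses with the C5 silyl ether of a trans-decalin enol ether to an oxocarbenium ion that is captured at C9. One operation joins arene and decalin, sets the quaternary centre by tether control and leaves a temporary oxolane bridge, opened later by benzylic hydrogenolysis to the C5 hydroxyl and the C11 methylene.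

Key step: step 6

Remark (numbering): ring A is C1–C4, C5, C10 and ring B is C5–C10; β is the face of the C5 oxygen; the target is the trans-decalin (5R,8S,9S,10S).
Remark (assumption): the configuration at C11 in 12–15 is left undefined because it becomes CH2 in step 8, and the C9 configuration of 6–9 is erased in step 5.
Remark (assumption): the ligand enantiomer in step 2 is assigned by analogy with the known sense of induction for 2-cyclohexenone.

Step 1
Reactants: 1 1,2,4,5-tetramethoxybenzene
Product: 3 2,3,5,6-tetramethoxybenzaldehyde, via 2,3,5,6-tetramethoxyphenyllithium 2 (not isolated)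
Conditions: n-BuLi, TMEDA, THF, 0 °C; DMF, 0 °C to rt; H2O
Reagents that add atoms: N,N-dimethylformamide, CN(C)C=O
Why: Directed ortho-lithiation between two methoxy groups followed by formylation of the aryllithium with DMF (Bouveault-type formylation) should give the aldehyde; no stereocentre is formed.

Step 2
Reactants: 4 4,4-dimethoxycyclohexa-2,5-dien-1-one
Product: 6 (5S,6S)-4,4-dimethoxy-5-methyl-6-(prop-2-en-1-yl)cyclohex-2-en-1-one, via methylzinc enolate 5 (not isolated)
Conditions: Me2Zn, Cu(OTf)2 (2 mol%), (R,S,S)-[1,1′-binaphthalene]-2,2′-diyl N,N-bis(1-phenylethyl)phosphoramidite (4 mol%), toluene, −25 °C; then allyl acetate, Pd(PPh3)4 (2 mol%), 0 °C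
Reagents that add atoms: dimethylzinc, C[Zn]C; allyl acetate, CC(=O)OCC=C
Why: Copper-catalysed asymmetric conjugate addition of the methyl group to one enantiotopic face of the achiral dienone sets C9 under ligand control, and Tsuji–Trost allylation of the zinc enolate anti to that methyl sets C10 trans to it.

Step 3
Reactants: 6 (5S,6S)-4,4-dimethoxy-5-methyl-6-(prop-2-en-1-yl)cyclohex-2-en-1-one
Product: 8 (4R,5S,6S)-4-hydroxy-6-methyl-4-(2-methylbut-3-en-2-yl)-5-(prop-2-en-1-yl)cyclohex-2-en-1-one, via ketal carbinol 7 (not isolated)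
Conditions: Me2C=CHCH2MgCl, THF, −78 °C; then 1 M HCl, THF, 0 °C
Reagents that add atoms: 3-methylbut-2-enylmagnesium chloride, CC(C)=CC[Mg]Cl; water, O
Why: The allylic Grignard reagent adds 1,2 through its γ-terminus (SE2′, six-membered transition state) along the equatorial trajectory, placing the tert-alkyl group equatorial and trans to the C10 allyl group so that C5 is set by substrate control with its oxygen axial; dilute acid then hydrolyses the allylic dimethyl ketal to the C8 ketone.

Step 4
Reactants: 8 (4R,5S,6S)-4-hydroxy-6-methyl-4-(2-methylbut-3-en-2-yl)-5-(prop-2-en-1-yl)cyclohex-2-en-1-one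
Product: 9 (1S,4aR,8aS)-4a-hydroxy-1,5,5-trimethyl-4a,5,8,8a-tetrahydronaphthalen-2(1H)-one
Conditions: second-generation Grubbs catalyst (H2IMes)(PCy3)Cl2Ru=CHPh (5 mol%), CH2Cl2, 40 °C
Reagents that add atoms: none
Why: Ring-closing olefin metathesis of the allyl and 1,1-dimethylallyl groups, held trans-diequatorial on C10 and C5, should close ring A as a trans-fused cyclohexene with loss of ethene; no stereocentre changes.

Step 5
Reactants: 9 (1S,4aR,8aS)-4a-hydroxy-1,5,5-trimethyl-4a,5,8,8a-tetrahydronaphthalen-2(1H)-one
Product: 11 trimethyl{[(4aR,8aS)-1,5,5-trimethyl-4a-(trimethylsilyloxy)-3,4,4a,5,6,7,8,8a-octahydronaphthalen-2-yl]oxy}silane, via bis-silyl dienol ether 10 (not isolated)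
Conditions: Me3SiOTf, Et3N, CH2Cl2, −78 to 0 °C; then 2-O2NC6H4SO2NHNH2, Et3N, rt; non-aqueous work-up
Reagents that add atoms: trimethylsilyl trifluoromethanesulfonate, C[Si](C)(C)OS(=O)(=O)C(F)(F)F
Why: Soft enolisation of the enone can occur only at the α′-carbon C9 (C7 is olefinic and C5 bears no hydrogen), which fixes the enol ether at C8=C9 while the C5 hydroxyl is silylated; diimide reduction then saturates the two disubstituted olefins but spares the tetrasubstituted enol ether, which removes the dienyl ionisation (aromatisation) pathway before acid is used.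

Step 6
Reactants: 11 trimethyl{[(4aR,8aS)-1,5,5-trimethyl-4a-(trimethylsilyloxy)-3,4,4a,5,6,7,8,8a-octahydronaphthalen-2-yl]oxy}silane; 3 2,3,5,6-tetramethoxybenzaldehyde
Product: 13 bridged ether ketone (5R,9S,10S): the saturated decalin-8-one in which C9 and the C5 oxygen are joined by a CH(2,3,5,6-tetramethoxyphenyl) unit, via oxocarbenium triflate 12 (not isolated)
Conditions: Me3SiOTf (0.2 equiv), 2,6-di-tert-butyl-4-methylpyridine (0.2 equiv), CH2Cl2, −78 to −30 °C
Reagents that add atoms: none
Why: Me3SiOTf activates aldehyde 3, the C5 silyl ether oxygen adds and hexamethyldisiloxane is expelled, so that the (E)-oxocarbenium ion 12 is generated while held on the β face of ring B by its C5–O bond. The tetrasubstituted silyl enol ether then attacks through C9, forming the C11–C9 bond and the C8 ketone and returning the silyl group to triflate, which makes the acid catalytic. The closest known reaction type is the silyl-ether/aldehyde oxocarbenium condensation coupled to an intramolecular Mukaiyama aldol addition (silyl enol ether Prins cyclisation, silyl-modified Sakurai cyclisation). The temporary oxolane O–C11–C9–C10–C5 closes in a 5-(enolexo)-endo-trig mode, the same formally strained but well-behaved mode as the Mannich closure of the aza-Cope–Mannich sequence, and gives a 6-oxabicyclo[3.2.1]octan-2-one fused to ring A. The new quaternary centre C9 is controlled by the tether alone: C11 can only be delivered to the face of C9 syn to the axial C5 oxygen, which puts the benzylic carbon axial and the methyl equatorial, while the configuration at C11 is irrelevant because it becomes a methylene group. The step needs site selectivity for C9 over C7, secured because the enol ether was fixed at C8=C9 in step 5, and preference for the tethered over the untethered aldol pathway, secured because silyl triflate promotes carbonyl addition of enol silanes only through oxocarbenium ions and an adduct formed on the α face could not close the ether.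

Step 7
Reactants: 13 bridged ether ketone
Product: 14 bridged ether (5R,9R,10S) with an exocyclic methylene group at C8
Conditions: Ph3PCH3Br, KOt-Bu, toluene, 90 °C
Reagents that add atoms: methyltriphenylphosphonium bromide, C[P+](c1ccccc1)(c1ccccc1)c1ccccc1.[Br-]
Why: Wittig methylenation of the hindered ketone next to the quaternary C9 should install the future C8 methyl carbon as an exocyclic olefin; no stereocentre is affected.

Step 8
Reactants: 14 bridged ether with an exocyclic methylene group at C8
Product: 16 (4aR,7S,8S,8aS)-4,4,7,8-tetramethyl-8-[(2,3,5,6-tetramethoxyphenyl)methyl]octahydronaphthalen-4a(2H)-ol, via saturated bridged ether 15 (not isolated)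
Conditions: H2 (4 atm), Pd(OH)2/C, EtOH–AcOH, rt
Reagents that add atoms: none
Why: Heterogeneous hydrogenation should deliver hydrogen to the exocyclic olefin from the α face, opposite the axial C9–C11 bridge, which sets the equatorial C8 methyl; hydrogenolysis of the electron-rich benzylic C11–O bond then releases the C5 tertiary alcohol and the C11 methylene.

Step 9
Reactants: 16 (4aR,7S,8S,8aS)-4,4,7,8-tetramethyl-8-[(2,3,5,6-tetramethoxyphenyl)methyl]octahydronaphthalen-4a(2H)-ol
Product: 17 3-{[(1S,2S,4aR,8aS)-4a-hydroxy-1,2,5,5-tetramethyldecahydronaphthalen-1-yl]methyl}-2,5-dimethoxycyclohexa-2,5-diene-1,4-dione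
Conditions: (NH4)2Ce(NO3)6, MeCN–H2O, 0 °C
Reagents that add atoms: water, O
Why: Oxidative demethylation of the 1,2,4,5-tetramethoxyarene by tetravalent cerium should give the 2,5-dimethoxy-1,4-benzoquinone (the two possible para-quinones are the same compound by symmetry); the stereocentres are untouched.

Step 10
Reactants: 17 3-{[(1S,2S,4aR,8aS)-4a-hydroxy-1,2,5,5-tetramethyldecahydronaphthalen-1-yl]methyl}-2,5-dimethoxycyclohexa-2,5-diene-1,4-dione
Product: 18 2-hydroxy-3-{[(1S,2S,4aR,8aS)-4a-hydroxy-1,2,5,5-tetramethyldecahydronaphthalen-1-yl]methyl}-5-methoxycyclohexa-2,5-diene-1,4-dione (the target)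
Conditions: KOH, MeOH–H2O, rt; then 1 M HCl to pH 4
Reagents that add atoms: potassium hydroxide, [K+].[OH-]
Why: Addition–elimination of hydroxide at the vinylogous ester flanked by the alkyl group, whose methoxy group is twisted out of conjugation and therefore the more reactive, should give the 2-hydroxy-5-methoxyquinone as its anion, which resists a second hydrolysis (selective vinylogous ester saponification); the base leaves the tertiary alcohol untouched.

Compound list
1 | 1,2,4,5-tetramethoxybenzene | COc1cc(OC)c(OC)cc1OC | starting material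
2 | 2,3,5,6-tetramethoxyphenyllithium | [Li]c1c(OC)c(OC)cc(OC)c1OC | intermediate
3 | 2,3,5,6-tetramethoxybenzaldehyde | O=Cc1c(OC)c(OC)cc(OC)c1OC | intermediate
4 | 4,4-dimethoxycyclohexa-2,5-dien-1-one | COC1(OC)C=CC(=O)C=C1 | starting material
5 | methylzinc (3S)-4,4-dimethoxy-3-methylcyclohexa-1,5-dien-1-olate | C[C@@H]1C(OC)(OC)C=CC(O[Zn]C)=C1 | intermediate
6 | (5S,6S)-4,4-dimethoxy-5-methyl-6-(prop-2-en-1-yl)cyclohex-2-en-1-one | C[C@@H]1C(OC)(OC)C=CC(=O)[C@H]1CC=C | intermediate
7 | (1R,5S,6S)-4,4-dimethoxy-5-methyl-1-(2-methylbut-3-en-2-yl)-6-(prop-2-en-1-yl)cyclohex-2-en-1-ol | C[C@@H]1C(OC)(OC)C=C[C@@](C(C)(C)C=C)(O)[C@H]1CC=C | intermediate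
8 | (4R,5S,6S)-4-hydroxy-6-methyl-4-(2-methylbut-3-en-2-yl)-5-(prop-2-en-1-yl)cyclohex-2-en-1-one | C[C@@H]1C(=O)C=C[C@@](C(C)(C)C=C)(O)[C@H]1CC=C | intermediate
9 | (1S,4aR,8aS)-4a-hydroxy-1,5,5-trimethyl-4a,5,8,8a-tetrahydronaphthalen-2(1H)-one | C[C@@H]1C(=O)C=C[C@@]2(O)[C@H]1CC=CC2(C)C | intermediate
10 | trimethyl{[(4aR,8aS)-1,5,5-trimethyl-4a-(trimethylsilyloxy)-4a,5,8,8a-tetrahydronaphthalen-2-yl]oxy}silane | CC1=C(O[Si](C)(C)C)C=C[C@@]2(O[Si](C)(C)C)[C@H]1CC=CC2(C)C | intermediate
11 | trimethyl{[(4aR,8aS)-1,5,5-trimethyl-4a-(trimethylsilyloxy)-3,4,4a,5,6,7,8,8a-octahydronaphthalen-2-yl]oxy}silane | CC1=C(O[Si](C)(C)C)CC[C@@]2(O[Si](C)(C)C)[C@H]1CCCC2(C)C | intermediate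
12 | oxocarbenium triflate: the C5 oxygen of 11 doubly bonded to the CH(2,3,5,6-tetramethoxyphenyl) carbon, enol ether intact | CC1=C(O[Si](C)(C)C)CC[C@@]2([O+]=Cc3c(OC)c(OC)cc(OC)c3OC)[C@H]1CCCC2(C)C.[O-]S(=O)(=O)C(F)(F)F | intermediate
13 | bridged ether ketone (5R,9S,10S; C11 undefined): 4,4,9-trimethyl-trans-decalin-8-one with a C5–O–CH(2,3,5,6-tetramethoxyphenyl)–C9 bridge | C1(c4c(OC)c(OC)cc(OC)c4OC)[C@@]2(C)C(=O)CC[C@@]3(O1)[C@H]2CCCC3(C)C | intermediate
14 | bridged ether (5R,9R,10S; C11 undefined) with C8 exocyclic methylene | C1(c4c(OC)c(OC)cc(OC)c4OC)[C@@]2(C)C(=C)CC[C@@]3(O1)[C@H]2CCCC3(C)C | intermediate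
15 | saturated bridged ether (5R,8S,9S,10S; C11 undefined) | C1(c4c(OC)c(OC)cc(OC)c4OC)[C@@]2(C)[C@@H](C)CC[C@@]3(O1)[C@H]2CCCC3(C)C | intermediate
16 | (4aR,7S,8S,8aS)-4,4,7,8-tetramethyl-8-[(2,3,5,6-tetramethoxyphenyl)methyl]octahydronaphthalen-4a(2H)-ol | COc1cc(OC)c(OC)c(C[C@@]2(C)[C@@H](C)CC[C@@]3(O)[C@H]2CCCC3(C)C)c1OC | intermediate
17 | 3-{[(1S,2S,4aR,8aS)-4a-hydroxy-1,2,5,5-tetramethyldecahydronaphthalen-1-yl]methyl}-2,5-dimethoxycyclohexa-2,5-diene-1,4-dione | COC1=CC(=O)C(OC)=C(C[C@@]2(C)[C@@H](C)CC[C@@]3(O)[C@H]2CCCC3(C)C)C1=O | intermediate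
18 | 2-hydroxy-3-{[(1S,2S,4aR,8aS)-4a-hydroxy-1,2,5,5-tetramethyldecahydronaphthalen-1-yl]methyl}-5-methoxycyclohexa-2,5-diene-1,4-dione (CNP0209468.2) | COC1=CC(=O)C(O)=C(C[C@@]2(C)[C@@H](C)CC[C@@]3(O)[C@H]2CCCC3(C)C)C1=O | target

Total step count: 10. Longest linear sequence: 9 steps (steps 2–10, from 4); step 1 is the convergent branch.

Steps most likely to fail

Step 6. The hindered C5 silyl ether may fail to add to the deactivated, di-ortho-substituted aldehyde, so that the oxocarbenium ion is never formed, or the enol ether may be lost by protodesilylation before it is captured. The fallback makes the carbon–carbon bond first and the ether second. Setting out from 11, MeLi (THF, 0 °C) would cleave both silyl groups to the lithium alkoxide–enolate; aldehyde 3 would be added at −78 °C in an alkoxide-directed aldol addition, and cold work-up would give the aldol adduct F1. A catalytic amount of camphorsulfonic acid in CH2Cl2 would then ionise the electron-rich benzylic alcohol and the C5 hydroxyl would trap the cation, so that the route is rejoined at 13.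

Step 3. Facial selectivity of the 1,2-addition may be poor because the flattened enone also offers an axial trajectory; attack through the α-terminus of the allylmetal or reversal of the addition could also intervene. The fallback adds to a saturated ketone, where two syn-axial hydrogens enforce equatorial attack, and restores the olefin afterwards. Setting out from 6, conjugate reduction with [(Ph3P)CuH]6 would give the saturated ketone F2. Addition of Me2C=CHCH2MgCl would give the ketal carbinol F3, hydrolysed on acidic work-up to the hydroxy ketone F4. Kinetic deprotonation at C7 with LiN(i-Pr)2 (2.2 equiv, −78 °C) and oxidation of the enolate with N-tert-butylbenzenesulfinimidoyl chloride would then reinstall the C6=C7 double bond and return to the route at 8.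

Step 8. Hydrogenolysis may stall after saturation of the olefin, because the benzylic C–O bond is shielded by two ortho methoxy groups and the quaternary carbon. The fallback lets the quinone open the bridge itself. Setting out from 15, oxidation with (NH4)2Ce(NO3)6 would give the bridged dimethoxyquinone F5. Reduction with Na2S2O4 (THF–H2O) would give the bridged hydroquinone F6, which should expel the C5 alkoxide to the ortho-quinone methide F7; its tautomerisation and aerobic work-up would return to the route at 17.

Further compounds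
F1 | step 6 | (1S,4aR,8aS)-4a-hydroxy-1-[hydroxy(2,3,5,6-tetramethoxyphenyl)methyl]-1,5,5-trimethyloctahydronaphthalen-2(1H)-one | OC(c4c(OC)c(OC)cc(OC)c4OC)[C@@]2(C)C(=O)CC[C@@]3(O)[C@H]2CCCC3(C)C
F2 | step 3 | (2S,3S)-4,4-dimethoxy-3-methyl-2-(prop-2-en-1-yl)cyclohexan-1-one | C[C@@H]1C(OC)(OC)CCC(=O)[C@H]1CC=C
F3 | step 3 | (1R,2S,3S)-4,4-dimethoxy-3-methyl-1-(2-methylbut-3-en-2-yl)-2-(prop-2-en-1-yl)cyclohexan-1-ol | C[C@@H]1C(OC)(OC)CC[C@@](C(C)(C)C=C)(O)[C@H]1CC=C
F4 | step 3 | (2S,3S,4R)-4-hydroxy-2-methyl-4-(2-methylbut-3-en-2-yl)-3-(prop-2-en-1-yl)cyclohexan-1-one | C[C@@H]1C(=O)CC[C@@](C(C)(C)C=C)(O)[C@H]1CC=C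
F5 | step 8 | bridged ether 15 with the arene replaced by a 2,5-dimethoxy-1,4-benzoquinon-3-yl group | C1(C4=C(OC)C(=O)C=C(OC)C4=O)[C@@]2(C)[C@@H](C)CC[C@@]3(O1)[C@H]2CCCC3(C)C
F6 | step 8 | bridged ether 15 with the arene replaced by a 3,6-dihydroxy-2,5-dimethoxyphenyl group | C1(c4c(OC)c(O)cc(OC)c4O)[C@@]2(C)[C@@H](C)CC[C@@]3(O1)[C@H]2CCCC3(C)C
F7 | step 8 | ring-opened ortho-quinone methide: 6-[(decalinyl)methylidene]-3-hydroxy-2,5-dimethoxycyclohexa-2,4-dien-1-one with free C5 hydroxyl | C(=C1C(OC)=C(O)C=C(OC)C1=O)[C@@]2(C)[C@@H](C)CC[C@@]3(O)[C@H]2CCCC3(C)C
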